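**Retrosynthetic overview**

1. Working backwards: global hydrogenolysis ⇐ cis-selective reduction of a lower-unit flavan-3-one ⇐ epoxidation/1,2-hydride shift of a lower-unit flav-3-ene ⇐ ring-closing metathesis (RCM) that closes ring C of the lower unit through C3=C4.
2. Enabling feature: in the lower unit, C4 is an unsubstituted benzylic CH2 on C4a of ring A, C4a is ortho to C8a–O1, and C3 is the only atom between C4 and the O1-bearing stereocentre C2. A vinyl group on C4a and an O1-(1-arylallyl) ether (C2 set by iridium catalysis) are therefore the two halves of C3=C4, and C3 is oxygenated cis afterwards.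
3. Interflavan bond C4(upper)–C6(lower): Friedel–Crafts capture of a flavan-4-yl cation by 4-(benzyloxy)-2,6-dihydroxybenzaldehyde. Its two free ring positions are equivalent and it already carries the future C4, so 4→6 connectivity only requires allylating the unhindered phenol (future O1).
4. Upper unit: the same tactic — iridium allylic etherification of a 2-vinylphenol, RCM through C3=C4, then epoxidation/methanolysis to a 4-methoxyflavan-3-ol electrophile.
5. Ring order: rings A and B are bought as benzaldehydes; upper ring C (step 6) → interflavan bond (step 9) → lower ring C (step 16).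

Key step: step 16

Assumption: the (Sa,Sc,Sc) enantiomer of the phosphoramidite ligand is taken as the one that gives the (S)-configured branched allyl aryl ethers in steps 5 and 13; if the sense of induction is the opposite, the mirror-image ligand is used in both steps.

**Route**

Step 1
Reactants: 1 4-(benzyloxy)benzaldehyde
Product: 2 ethyl (2E)-3-[4-(benzyloxy)phenyl]prop-2-enoate
Conditions: Ph3P=CHCO2Et, toluene, 90 °C
Reagents that add atoms: (carbethoxymethylene)triphenylphosphorane, CCOC(=O)C=P(c1ccccc1)(c1ccccc1)c1ccccc1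
Why: Wittig olefination with a stabilised ylide should give the (E)-cinnamate selectively.

Step 2
Reactants: 2 ethyl (2E)-3-[4-(benzyloxy)phenyl]prop-2-enoate
Product: 3 (2E)-3-[4-(benzyloxy)phenyl]prop-2-en-1-ol
Conditions: (Me2CHCH2)2AlH (DIBAL-H), CH2Cl2, −78 °C; aqueous Rochelle salt
Reagents that add atoms: none
Why: 1,2-reduction of the conjugated ester by the aluminium hydride at low temperature should give the allylic alcohol without touching the alkene or the benzyl ether.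

Step 3
Reactants: 3 (2E)-3-[4-(benzyloxy)phenyl]prop-2-en-1-ol
Product: 4 (2E)-3-[4-(benzyloxy)phenyl]prop-2-en-1-yl methyl carbonate
Conditions: ClCO2Me, pyridine, CH2Cl2, 0 °C
Reagents that add atoms: methyl chloroformate, COC(=O)Cl
Why: O-acylation of the primary allylic alcohol (carbonate formation) installs the leaving group needed for iridium-catalysed allylic substitution.

Step 4
Reactants: 5 4-(benzyloxy)-2-hydroxybenzaldehyde
Product: 6 5-(benzyloxy)-2-ethenylphenol
Conditions: Ph3PCH3Br, KOtBu (2.5 equiv), THF, 0 °C → rt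
Reagents that add atoms: methyltriphenylphosphonium bromide, C[P+](c1ccccc1)(c1ccccc1)c1ccccc1.[Br-]
Why: Wittig methylenation of a salicylaldehyde tolerates the phenoxide formed by the excess base and should give the 2-vinylphenol on work-up.

Step 5
Reactants: 6 5-(benzyloxy)-2-ethenylphenol; 4 (2E)-3-[4-(benzyloxy)phenyl]prop-2-en-1-yl methyl carbonate
Product: 7 4-(benzyloxy)-2-{[(1S)-1-[4-(benzyloxy)phenyl]prop-2-en-1-yl]oxy}-1-ethenylbenzene
Conditions: LiN(SiMe3)2 (1.0 equiv), THF; [Ir(cod)Cl]2 (2 mol %), (Sa,Sc,Sc)-(1,1'-binaphthalene-2,2'-diyl) N,N-bis(1-phenylethyl)phosphoramidite (4 mol %), THF, rt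
Reagents that add atoms: none
Why: In this iridium-catalysed asymmetric allylic etherification the phenoxide should attack the aryl-substituted terminus of the allyl complex, and the chiral phosphoramidite catalyst sets the (S) configuration of the new O-bearing centre (the future C2 of the upper unit).

Step 6
Reactants: 7 4-(benzyloxy)-2-{[(1S)-1-[4-(benzyloxy)phenyl]prop-2-en-1-yl]oxy}-1-ethenylbenzene
Product: 8 (2S)-7-(benzyloxy)-2-[4-(benzyloxy)phenyl]-2H-chromene
Conditions: second-generation Grubbs catalyst RuCl2(=CHPh)(H2IMes)(PCy3) (3 mol %), CH2Cl2 (0.01 M), 40 °C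
Reagents that add atoms: none
Why: Ring-closing olefin metathesis of the 2-vinylphenyl 1-arylallyl ether should close ring C of the upper unit as the C3=C4 alkene with loss of ethene, leaving the stereocentre untouched.

Step 7
Reactants: 8 (2S)-7-(benzyloxy)-2-[4-(benzyloxy)phenyl]-2H-chromene
Product: 10 (2R,3S,4R)-7-(benzyloxy)-2-[4-(benzyloxy)phenyl]-4-methoxychroman-3-ol, via upper flavene 3,4-epoxide 9 (not isolated)
Conditions: DMDO, acetone/CH2Cl2, −40 °C; then MeOH, −40 °C → rt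
Reagents that add atoms: dimethyldioxirane, CC1(C)OO1; methanol, CO
Why: Epoxidation by the dioxirane should occur anti to the 2-aryl group and solvolytic opening of the labile benzylic epoxide at C4 by methanol gives the 2,3-trans 4-methoxyflavan-3-ol, C3 being set by the epoxidation face while the C4 configuration is irrelevant because C4 is ionised in step 9.

Step 8
Reactants: 11 2,4,6-trihydroxybenzaldehyde
Product: 12 4-(benzyloxy)-2,6-dihydroxybenzaldehyde
Conditions: BnBr (1.0 equiv), K2CO3 (1.0 equiv), DMF, 0 °C → rt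
Reagents that add atoms: benzyl bromide, BrCc1ccccc1
Why: Williamson etherification should select the 4-hydroxyl, the only one not hydrogen-bonded to the formyl group and the most acidic, which keeps the ring symmetric.

Step 9
Reactants: 10 (2R,3S,4R)-7-(benzyloxy)-2-[4-(benzyloxy)phenyl]-4-methoxychroman-3-ol; 12 4-(benzyloxy)-2,6-dihydroxybenzaldehyde
Product: 13 4-(benzyloxy)-3-{(2R,3S,4S)-7-(benzyloxy)-2-[4-(benzyloxy)phenyl]-3-hydroxychroman-4-yl}-2,6-dihydroxybenzaldehyde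
Conditions: BF3·OEt2 (0.5 equiv), 12 (3 equiv), CH2Cl2/1,4-dioxane, −20 → 0 °C
Reagents that add atoms: none
Why: Lewis-acid ionisation of the 4-methoxy group gives the flavan-4-yl cation (stabilised by O1 and the 7-benzyloxy group), which is captured in a Friedel–Crafts alkylation by either of the two equivalent ring positions of the symmetric aldehyde, attack anti to the 3-hydroxyl of the 2,3-trans cation setting the 3,4-trans (4S) centre.

Step 10
Reactants: 14 3,4-bis(benzyloxy)benzaldehyde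
Product: 15 ethyl (2E)-3-[3,4-bis(benzyloxy)phenyl]prop-2-enoate
Conditions: Ph3P=CHCO2Et, toluene, 90 °C
Reagents that add atoms: (carbethoxymethylene)triphenylphosphorane, CCOC(=O)C=P(c1ccccc1)(c1ccccc1)c1ccccc1
Why: Wittig olefination with a stabilised ylide should give the (E)-cinnamate selectively.

Step 11
Reactants: 15 ethyl (2E)-3-[3,4-bis(benzyloxy)phenyl]prop-2-enoate
Product: 16 (2E)-3-[3,4-bis(benzyloxy)phenyl]prop-2-en-1-ol
Conditions: (Me2CHCH2)2AlH (DIBAL-H), CH2Cl2, −78 °C; aqueous Rochelle salt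
Reagents that add atoms: none
Why: 1,2-reduction of the conjugated ester by the aluminium hydride should give the allylic alcohol with the alkene and benzyl ethers intact.

Step 12
Reactants: 16 (2E)-3-[3,4-bis(benzyloxy)phenyl]prop-2-en-1-ol
Product: 17 (2E)-3-[3,4-bis(benzyloxy)phenyl]prop-2-en-1-yl methyl carbonate
Conditions: ClCO2Me, pyridine, CH2Cl2, 0 °C
Reagents that add atoms: methyl chloroformate, COC(=O)Cl
Why: O-acylation of the primary allylic alcohol (carbonate formation) installs the leaving group for the second iridium-catalysed etherification.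

Step 13
Reactants: 13 4-(benzyloxy)-3-{(2R,3S,4S)-7-(benzyloxy)-2-[4-(benzyloxy)phenyl]-3-hydroxychroman-4-yl}-2,6-dihydroxybenzaldehyde; 17 (2E)-3-[3,4-bis(benzyloxy)phenyl]prop-2-en-1-yl methyl carbonate
Product: 18 4-(benzyloxy)-3-{(2R,3S,4S)-7-(benzyloxy)-2-[4-(benzyloxy)phenyl]-3-hydroxychroman-4-yl}-6-{[(1S)-1-[3,4-bis(benzyloxy)phenyl]prop-2-en-1-yl]oxy}-2-hydroxybenzaldehyde
Conditions: LiN(SiMe3)2 (1.0 equiv), THF; [Ir(cod)Cl]2 (4 mol %), the (Sa,Sc,Sc)-phosphoramidite of step 5 (8 mol %), THF, 40 °C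
Reagents that add atoms: none
Why: In this iridium-catalysed asymmetric allylic etherification only the ring A phenol flanked by the formyl group and a ring hydrogen should be accessible, the other being blocked between the formyl group and the flavan-4-yl substituent, and the catalyst sets the (S) centre that becomes C2 of the lower unit.

Step 14
Reactants: 18 4-(benzyloxy)-3-{(2R,3S,4S)-7-(benzyloxy)-2-[4-(benzyloxy)phenyl]-3-hydroxychroman-4-yl}-6-{[(1S)-1-[3,4-bis(benzyloxy)phenyl]prop-2-en-1-yl]oxy}-2-hydroxybenzaldehyde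
Product: 19 2,4-bis(benzyloxy)-3-{(2R,3S,4S)-3,7-bis(benzyloxy)-2-[4-(benzyloxy)phenyl]chroman-4-yl}-6-{[(1S)-1-[3,4-bis(benzyloxy)phenyl]prop-2-en-1-yl]oxy}benzaldehyde
Conditions: NaH (2.5 equiv), BnBr (2.5 equiv), DMF, 0 °C → rt
Reagents that add atoms: benzyl bromide, BrCc1ccccc1
Why: Williamson etherification of the remaining phenol and of the secondary 3-hydroxyl should cap all hydroxyls, the non-enolisable aldehyde and the allylic ether being stable to the base.

Step 15
Reactants: 19 2,4-bis(benzyloxy)-3-{(2R,3S,4S)-3,7-bis(benzyloxy)-2-[4-(benzyloxy)phenyl]chroman-4-yl}-6-{[(1S)-1-[3,4-bis(benzyloxy)phenyl]prop-2-en-1-yl]oxy}benzaldehyde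
Product: 20 (2R,3S,4S)-3,7-bis(benzyloxy)-2-[4-(benzyloxy)phenyl]-4-[2,6-bis(benzyloxy)-4-{[(1S)-1-[3,4-bis(benzyloxy)phenyl]prop-2-en-1-yl]oxy}-3-ethenylphenyl]chroman
Conditions: Ph3PCH3Br, KOtBu (1.5 equiv), THF, 0 °C → rt
Reagents that add atoms: methyltriphenylphosphonium bromide, C[P+](c1ccccc1)(c1ccccc1)c1ccccc1.[Br-]
Why: Wittig methylenation of the 2,6-dialkoxybenzaldehyde turns the formyl carbon into the terminal vinyl partner (future C4) under non-acidic conditions that leave the ionisable allylic ether intact.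

Step 16
Reactants: 20 (2R,3S,4S)-3,7-bis(benzyloxy)-2-[4-(benzyloxy)phenyl]-4-[2,6-bis(benzyloxy)-4-{[(1S)-1-[3,4-bis(benzyloxy)phenyl]prop-2-en-1-yl]oxy}-3-ethenylphenyl]chroman
Product: 21 (2R,3S,4S)-3,7-bis(benzyloxy)-2-[4-(benzyloxy)phenyl]-4-{(2S)-5,7-bis(benzyloxy)-2-[3,4-bis(benzyloxy)phenyl]-2H-chromen-6-yl}chroman
Conditions: second-generation Grubbs catalyst RuCl2(=CHPh)(H2IMes)(PCy3) (5 mol %), CH2Cl2 (0.005 M), 40 °C
Reagents that add atoms: none
Why: The ruthenium benzylidene should first exchange onto the unhindered vinyl group of the allylic ether (the C3 terminus); the new alkylidene then adds intramolecularly to the styrene on C4a to give a ruthenacyclobutane, and cycloreversion releases the C3=C4 alkene with loss of ethene. The closest known reaction type is the RCM of 2-vinylphenyl 1-substituted-allyl ethers to 2-substituted 2H-chromenes, already used in step 6. The six-membered ring C of the lower unit closes by ring-closing olefin metathesis, forming the C3=C4 bond, which is cis by ring constraint and conjugated with ring A. No stereocentre is created: C2 of the lower unit, set in step 13, lies next to the reacting alkene but is not part of it, and with no acid or base present it should be carried through unchanged, while C3 is deliberately left at the alkene level so that hydride delivery can set it later. The step needs chemoselectivity for the two terminal alkenes and six-ring closure instead of intermolecular cross-metathesis; the substrate has no other C=C bond, all hydroxyls are capped as ethers, and the two alkene-bearing groups sit ortho to each other on ring A, which together with high dilution favours cyclisation.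

Step 17
Reactants: 21 (2R,3S,4S)-3,7-bis(benzyloxy)-2-[4-(benzyloxy)phenyl]-4-{(2S)-5,7-bis(benzyloxy)-2-[3,4-bis(benzyloxy)phenyl]-2H-chromen-6-yl}chroman
Product: 23 (2R)-5,7-bis(benzyloxy)-2-[3,4-bis(benzyloxy)phenyl]-6-{(2R,3S,4S)-3,7-bis(benzyloxy)-2-[4-(benzyloxy)phenyl]chroman-4-yl}chroman-3-one, via lower-unit 3,4-epoxide 22 (not isolated)
Conditions: DMDO, acetone/CH2Cl2, −40 °C; then ZnI2 (10 mol %), −40 → 0 °C
Reagents that add atoms: dimethyldioxirane, CC1(C)OO1
Why: The dioxirane should epoxidise the electron-rich C3=C4 alkene, and opening of the epoxide at C4 to a cation stabilised by the 5- and 7-benzyloxy groups and O1 followed by 1,2-hydride shift from C3 (Meinwald rearrangement) gives the 3-ketone, so that either epoxide face leads to the same product and C2 is not involved.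

Step 18
Reactants: 23 (2R)-5,7-bis(benzyloxy)-2-[3,4-bis(benzyloxy)phenyl]-6-{(2R,3S,4S)-3,7-bis(benzyloxy)-2-[4-(benzyloxy)phenyl]chroman-4-yl}chroman-3-one
Product: 24 (2R,3R)-5,7-bis(benzyloxy)-2-[3,4-bis(benzyloxy)phenyl]-6-{(2R,3S,4S)-3,7-bis(benzyloxy)-2-[4-(benzyloxy)phenyl]chroman-4-yl}chroman-3-ol
Conditions: LiBH(s-Bu)3 (L-Selectride), THF, −78 °C; then H2O
Reagents that add atoms: none
Why: In this diastereoselective ketone reduction the bulky borohydride should attack C3 equatorially, from the face anti to the 2-aryl group, giving the axial 3-hydroxyl of the 2,3-cis (2R,3R) epicatechin unit at a temperature too low for enolisation at C2.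

Step 19
Reactants: 24 (2R,3R)-5,7-bis(benzyloxy)-2-[3,4-bis(benzyloxy)phenyl]-6-{(2R,3S,4S)-3,7-bis(benzyloxy)-2-[4-(benzyloxy)phenyl]chroman-4-yl}chroman-3-ol
Product: 25 (2R,3S,4S)-2-(4-hydroxyphenyl)-4-[(2R,3R)-2-(3,4-dihydroxyphenyl)-3,5,7-trihydroxychroman-6-yl]chroman-3,7-diol (CNP0263196.4)
Conditions: H2 (1 atm), Pd(OH)2/C, THF/MeOH, rt
Reagents that add atoms: none
Why: Hydrogenolysis of the seven benzyl ethers should release all hydroxyls under mild conditions that leave the cyclic C2–O1 ethers, the interflavan C4–C6 bond and all five stereocentres untouched.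

**Compound list**

1 | 4-(benzyloxy)benzaldehyde | O=Cc1ccc(OCc2ccccc2)cc1 | starting material
2 | ethyl (2E)-3-[4-(benzyloxy)phenyl]prop-2-enoate | CCOC(=O)/C=C/c1ccc(OCc2ccccc2)cc1 | intermediate
3 | (2E)-3-[4-(benzyloxy)phenyl]prop-2-en-1-ol | OC/C=C/c1ccc(OCc2ccccc2)cc1 | intermediate
4 | (2E)-3-[4-(benzyloxy)phenyl]prop-2-en-1-yl methyl carbonate | COC(=O)OC/C=C/c1ccc(OCc2ccccc2)cc1 | intermediate
5 | 4-(benzyloxy)-2-hydroxybenzaldehyde | O=Cc1ccc(OCc2ccccc2)cc1O | starting material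
6 | 5-(benzyloxy)-2-ethenylphenol | C=Cc1ccc(OCc2ccccc2)cc1O | intermediate
7 | 4-(benzyloxy)-2-{[(1S)-1-[4-(benzyloxy)phenyl]prop-2-en-1-yl]oxy}-1-ethenylbenzene | C(c1ccccc1)Oc1ccc([C@H](C=C)Oc2cc(OCc3ccccc3)ccc2C=C)cc1 | intermediate
8 | (2S)-7-(benzyloxy)-2-[4-(benzyloxy)phenyl]-2H-chromene | C(c1ccccc1)Oc1ccc([C@H]2Oc3cc(OCc4ccccc4)ccc3C=C2)cc1 | intermediate
9 | (2R)-7-(benzyloxy)-2-[4-(benzyloxy)phenyl]-3,4-epoxychroman, oxirane oxygen anti to the 2-aryl group | C(c1ccccc1)Oc1ccc([C@H]2Oc3cc(OCc4ccccc4)ccc3[C@@H]5O[C@@H]52)cc1 | intermediate (not isolated)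
10 | (2R,3S,4R)-7-(benzyloxy)-2-[4-(benzyloxy)phenyl]-4-methoxychroman-3-ol | C(c1ccccc1)Oc1ccc([C@H]2Oc3cc(OCc4ccccc4)ccc3[C@@H](OC)[C@@H]2O)cc1 | intermediate
11 | 2,4,6-trihydroxybenzaldehyde | O=Cc1c(O)cc(O)cc1O | starting material
12 | 4-(benzyloxy)-2,6-dihydroxybenzaldehyde | O=Cc1c(O)cc(OCc2ccccc2)cc1O | intermediate
13 | 4-(benzyloxy)-3-{(2R,3S,4S)-7-(benzyloxy)-2-[4-(benzyloxy)phenyl]-3-hydroxychroman-4-yl}-2,6-dihydroxybenzaldehyde | C(c1ccccc1)Oc1ccc([C@H]2Oc3cc(OCc4ccccc4)ccc3[C@@H](c3c(OCc4ccccc4)cc(O)c(C=O)c3O)[C@@H]2O)cc1 | intermediate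
14 | 3,4-bis(benzyloxy)benzaldehyde | O=Cc1ccc(OCc2ccccc2)c(OCc2ccccc2)c1 | starting material
15 | ethyl (2E)-3-[3,4-bis(benzyloxy)phenyl]prop-2-enoate | CCOC(=O)/C=C/c1ccc(OCc2ccccc2)c(OCc2ccccc2)c1 | intermediate
16 | (2E)-3-[3,4-bis(benzyloxy)phenyl]prop-2-en-1-ol | OC/C=C/c1ccc(OCc2ccccc2)c(OCc2ccccc2)c1 | intermediate
17 | (2E)-3-[3,4-bis(benzyloxy)phenyl]prop-2-en-1-yl methyl carbonate | COC(=O)OC/C=C/c1ccc(OCc2ccccc2)c(OCc2ccccc2)c1 | intermediate
18 | 4-(benzyloxy)-3-{(2R,3S,4S)-7-(benzyloxy)-2-[4-(benzyloxy)phenyl]-3-hydroxychroman-4-yl}-6-{[(1S)-1-[3,4-bis(benzyloxy)phenyl]prop-2-en-1-yl]oxy}-2-hydroxybenzaldehyde | C(c1ccccc1)Oc1ccc([C@H]2Oc3cc(OCc4ccccc4)ccc3[C@@H](c3c(OCc4ccccc4)cc(O[C@@H](C=C)c4ccc(OCc5ccccc5)c(OCc5ccccc5)c4)c(C=O)c3O)[C@@H]2O)cc1 | intermediate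
19 | 2,4-bis(benzyloxy)-3-{(2R,3S,4S)-3,7-bis(benzyloxy)-2-[4-(benzyloxy)phenyl]chroman-4-yl}-6-{[(1S)-1-[3,4-bis(benzyloxy)phenyl]prop-2-en-1-yl]oxy}benzaldehyde | C(c1ccccc1)Oc1ccc([C@H]2Oc3cc(OCc4ccccc4)ccc3[C@@H](c3c(OCc4ccccc4)cc(O[C@@H](C=C)c4ccc(OCc5ccccc5)c(OCc5ccccc5)c4)c(C=O)c3OCc6ccccc6)[C@@H]2OCc7ccccc7)cc1 | intermediate
20 | (2R,3S,4S)-3,7-bis(benzyloxy)-2-[4-(benzyloxy)phenyl]-4-[2,6-bis(benzyloxy)-4-{[(1S)-1-[3,4-bis(benzyloxy)phenyl]prop-2-en-1-yl]oxy}-3-ethenylphenyl]chroman | C(c1ccccc1)Oc1ccc([C@H]2Oc3cc(OCc4ccccc4)ccc3[C@@H](c3c(OCc4ccccc4)cc(O[C@@H](C=C)c4ccc(OCc5ccccc5)c(OCc5ccccc5)c4)c(C=C)c3OCc6ccccc6)[C@@H]2OCc7ccccc7)cc1 | intermediate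
21 | (2R,3S,4S)-3,7-bis(benzyloxy)-2-[4-(benzyloxy)phenyl]-4-{(2S)-5,7-bis(benzyloxy)-2-[3,4-bis(benzyloxy)phenyl]-2H-chromen-6-yl}chroman | C(c1ccccc1)Oc1ccc([C@H]2Oc3cc(OCc4ccccc4)ccc3[C@@H](c3c(OCc4ccccc4)cc4c(c3OCc6ccccc6)C=C[C@@H](c3ccc(OCc5ccccc5)c(OCc5ccccc5)c3)O4)[C@@H]2OCc7ccccc7)cc1 | intermediate
22 | 3,4-epoxide of the chromene unit of 21 (lower C2 R, oxirane oxygen anti to the 2-aryl group) | C(c1ccccc1)Oc1ccc([C@H]2Oc3cc(OCc4ccccc4)ccc3[C@@H](c3c(OCc4ccccc4)cc4c(c3OCc6ccccc6)[C@@H]8O[C@@H]8[C@@H](c3ccc(OCc5ccccc5)c(OCc5ccccc5)c3)O4)[C@@H]2OCc7ccccc7)cc1 | intermediate (not isolated)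
23 | (2R)-5,7-bis(benzyloxy)-2-[3,4-bis(benzyloxy)phenyl]-6-{(2R,3S,4S)-3,7-bis(benzyloxy)-2-[4-(benzyloxy)phenyl]chroman-4-yl}chroman-3-one | C(c1ccccc1)Oc1ccc([C@H]2Oc3cc(OCc4ccccc4)ccc3[C@@H](c3c(OCc4ccccc4)cc4c(c3OCc6ccccc6)CC(=O)[C@@H](c3ccc(OCc5ccccc5)c(OCc5ccccc5)c3)O4)[C@@H]2OCc7ccccc7)cc1 | intermediate
24 | (2R,3R)-5,7-bis(benzyloxy)-2-[3,4-bis(benzyloxy)phenyl]-6-{(2R,3S,4S)-3,7-bis(benzyloxy)-2-[4-(benzyloxy)phenyl]chroman-4-yl}chroman-3-ol | C(c1ccccc1)Oc1ccc([C@H]2Oc3cc(OCc4ccccc4)ccc3[C@@H](c3c(OCc4ccccc4)cc4c(c3OCc6ccccc6)C[C@@H](O)[C@@H](c3ccc(OCc5ccccc5)c(OCc5ccccc5)c3)O4)[C@@H]2OCc7ccccc7)cc1 | intermediate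
25 | (2R,3S,4S)-2-(4-hydroxyphenyl)-4-[(2R,3R)-2-(3,4-dihydroxyphenyl)-3,5,7-trihydroxychroman-6-yl]chroman-3,7-diol | Oc1ccc([C@H]2Oc3cc(O)ccc3[C@@H](c3c(O)cc4c(c3O)C[C@@H](O)[C@@H](c3ccc(O)c(O)c3)O4)[C@@H]2O)cc1 | target

**Step count and risks**

Total step count: 19. Longest linear sequence: 14 steps (1 → 2 → 3 → 4 → 7 → 8 → 10 → 13 → 18 → 19 → 20 → 21 → 23 → 24 → 25; steps 1, 2, 3, 5, 6, 7, 9 and 13 to 19).

Steps most likely to fail:

1. Step 9 (interflavan coupling). The hydrogen-bonded acylphloroglucinol may capture the flavan-4-yl cation too slowly. Self-condensation of the cation with ring A of a second electrophile molecule, and loss of 3,4-trans facial selectivity, could then take over. The fallback sets out from 10 and returns at 13. Compound 10 would be condensed with a large excess of benzene-1,3,5-triol (BF3·OEt2, dioxane), the classical and most nucleophilic acceptor for flavan-4-yl cations, to give (2R,3S,4S)-7-(benzyloxy)-2-[4-(benzyloxy)phenyl]-4-(2,4,6-trihydroxyphenyl)chroman-3-ol F1, in which the two free ring positions are again equivalent. Magnesium-mediated ortho-formylation (MgCl2, Et3N, paraformaldehyde, MeCN) should then give 3-{(2R,3S,4S)-7-(benzyloxy)-2-[4-(benzyloxy)phenyl]-3-hydroxychroman-4-yl}-2,4,6-trihydroxybenzaldehyde F2. Benzylation (BnBr, KHCO3, DMF) of the hydroxyl para to the formyl group, the only one not hydrogen-bonded, leads back to 13.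

2. Step 13 (second allylic etherification). Discrimination between the two ring A phenols may be incomplete; allylation of the hindered one would lead into the 4→8 series. The fallback sets out from 13 and returns at 19. The unhindered phenol would first be silylated selectively with the bulky (Me2CH)3SiCl and imidazole to give 4-(benzyloxy)-3-{(2R,3S,4S)-7-(benzyloxy)-2-[4-(benzyloxy)phenyl]-3-hydroxychroman-4-yl}-2-hydroxy-6-[(triisopropylsilyl)oxy]benzaldehyde F3. The remaining phenol and the 3-hydroxyl would be benzylated (NaH, BnBr) to 2,4-bis(benzyloxy)-3-{(2R,3S,4S)-3,7-bis(benzyloxy)-2-[4-(benzyloxy)phenyl]chroman-4-yl}-6-[(triisopropylsilyl)oxy]benzaldehyde F4. Desilylation with Bu4NF should give 2,4-bis(benzyloxy)-3-{(2R,3S,4S)-3,7-bis(benzyloxy)-2-[4-(benzyloxy)phenyl]chroman-4-yl}-6-hydroxybenzaldehyde F5, whose single free phenol is then etherified with 17 under the conditions of step 13 to give 19.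

3. Step 17 (epoxidation and hydride shift). The ring-opened C4 cation may be captured by a nucleophile, or the dioxirane may over-oxidise the electron-rich rings, before the 1,2-hydride shift takes place. The fallback sets out from 21 and returns at 23. Hydroboration–oxidation (BH3·SMe2, THF; then NaOH/H2O2), which adds anti to the 2-aryl group with boron at C3, should give (2R,3S)-5,7-bis(benzyloxy)-2-[3,4-bis(benzyloxy)phenyl]-6-{(2R,3S,4S)-3,7-bis(benzyloxy)-2-[4-(benzyloxy)phenyl]chroman-4-yl}chroman-3-ol F6. Oxidation of this 2,3-trans alcohol with Dess–Martin periodinane gives 23.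

**Further compounds**

F1 | step 9 | (2R,3S,4S)-7-(benzyloxy)-2-[4-(benzyloxy)phenyl]-4-(2,4,6-trihydroxyphenyl)chroman-3-ol | C(c1ccccc1)Oc1ccc([C@H]2Oc3cc(OCc4ccccc4)ccc3[C@@H](c3c(O)cc(O)cc3O)[C@@H]2O)cc1
F2 | step 9 | 3-{(2R,3S,4S)-7-(benzyloxy)-2-[4-(benzyloxy)phenyl]-3-hydroxychroman-4-yl}-2,4,6-trihydroxybenzaldehyde | C(c1ccccc1)Oc1ccc([C@H]2Oc3cc(OCc4ccccc4)ccc3[C@@H](c3c(O)cc(O)c(C=O)c3O)[C@@H]2O)cc1
F3 | step 13 | 4-(benzyloxy)-3-{(2R,3S,4S)-7-(benzyloxy)-2-[4-(benzyloxy)phenyl]-3-hydroxychroman-4-yl}-2-hydroxy-6-[(triisopropylsilyl)oxy]benzaldehyde | C(c1ccccc1)Oc1ccc([C@H]2Oc3cc(OCc4ccccc4)ccc3[C@@H](c3c(OCc4ccccc4)cc(O[Si](C(C)C)(C(C)C)C(C)C)c(C=O)c3O)[C@@H]2O)cc1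
F4 | step 13 | 2,4-bis(benzyloxy)-3-{(2R,3S,4S)-3,7-bis(benzyloxy)-2-[4-(benzyloxy)phenyl]chroman-4-yl}-6-[(triisopropylsilyl)oxy]benzaldehyde | C(c1ccccc1)Oc1ccc([C@H]2Oc3cc(OCc4ccccc4)ccc3[C@@H](c3c(OCc4ccccc4)cc(O[Si](C(C)C)(C(C)C)C(C)C)c(C=O)c3OCc6ccccc6)[C@@H]2OCc7ccccc7)cc1
F5 | step 13 | 2,4-bis(benzyloxy)-3-{(2R,3S,4S)-3,7-bis(benzyloxy)-2-[4-(benzyloxy)phenyl]chroman-4-yl}-6-hydroxybenzaldehyde | C(c1ccccc1)Oc1ccc([C@H]2Oc3cc(OCc4ccccc4)ccc3[C@@H](c3c(OCc4ccccc4)cc(O)c(C=O)c3OCc6ccccc6)[C@@H]2OCc7ccccc7)cc1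
F6 | step 17 | (2R,3S)-5,7-bis(benzyloxy)-2-[3,4-bis(benzyloxy)phenyl]-6-{(2R,3S,4S)-3,7-bis(benzyloxy)-2-[4-(benzyloxy)phenyl]chroman-4-yl}chroman-3-ol | C(c1ccccc1)Oc1ccc([C@H]2Oc3cc(OCc4ccccc4)ccc3[C@@H](c3c(OCc4ccccc4)cc4c(c3OCc6ccccc6)C[C@H](O)[C@@H](c3ccc(OCc5ccccc5)c(OCc5ccccc5)c3)O4)[C@@H]2OCc7ccccc7)cc1
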